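**Retrosynthetic overview**
1. Target 13 ⇒ aryl–C(sp3) bond: visible-light Ir/Ni decarboxylative arylation of the hydroxy fatty acid 10 with unprotected 5-bromoresorcinol 11.
2. Acid 10 ⇒ Z-selective Wittig between hydroxy aldehyde 8 and the ylide of phosphonium salt 2 (from 9-bromononanoic acid 1).
3. Aldehyde 8 ⇒ ozonolysis of alkenol 6 ⇒ (S)-propylene oxide 4 + the Grignard reagent of 7-bromohept-1-ene 3.
4. The single stereocentre is bought in 4 and never touched; no ring is formed (the arene is bought in 11).

Structure read from the SMILES: 5-[(8Z,16S)-16-hydroxyheptadec-8-en-1-yl]benzene-1,3-diol, with an (S)-carbinol and a (Z)-alkene.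

**Step 1**
Reactants: 1 9-bromononanoic acid
Product: 2 (8-carboxyoctyl)triphenylphosphonium bromide
Conditions: PPh3 (1.05 equiv), MeCN, reflux, 48 h; Et2O trituration
Reagents that add atoms: triphenylphosphine, c1ccc(cc1)P(c1ccccc1)c1ccccc1
Why: SN2 quaternisation of PPh3 by the primary bromide (phosphonium salt formation); the free acid is inert.

**Step 2**
Reactants: 3 7-bromohept-1-ene; 4 (S)-2-methyloxirane [(S)-propylene oxide, ≥99% ee]
Product: 6 (2S)-dec-9-en-2-ol, via hept-6-en-1-ylmagnesium bromide 5 (not isolated)
Conditions: 3 (1.3 equiv), Mg, THF, 25→40 °C; then CuI (10 mol%), 4, −30→0 °C; 1 M HCl work-up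
Reagents that add atoms: none
Why: Copper-catalysed Grignard opening of the epoxide (SN2 at the unsubstituted CH2), so the C–O stereocentre of 4 is not involved and its (S) configuration is carried over unchanged.

**Step 3**
Reactants: 6 (2S)-dec-9-en-2-ol
Product: 8 (8S)-8-hydroxynonanal, via secondary ozonide 7 (not isolated)
Conditions: O3, CH2Cl2, −78 °C (Sudan red end point); then Me2S (5 equiv), −78→25 °C; used directly
Reagents that add atoms: ozone, [O-][O+]=O
Why: Criegee ozonolysis of the terminal alkene with reductive work-up; the isolated secondary alcohol and its stereocentre are untouched at −78 °C.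

**Step 4**
Reactants: 8 (8S)-8-hydroxynonanal; 2 (8-carboxyoctyl)triphenylphosphonium bromide
Product: 10 (9Z,17S)-17-hydroxyoctadec-9-enoic acid, via sodium ylide carboxylate 9 (not isolated)
Conditions: 2 (2.0 equiv), NaN(SiMe3)2 (4.0 equiv), THF, 0 °C; then 8, −78→25 °C; aq HCl to pH 3; base/acid extraction removes Ph3PO
Reagents that add atoms: none
Why: Z-selective Wittig olefination of a non-stabilised, lithium-free ylide with an aliphatic aldehyde under kinetic control (Z:E typically ≥95:5), of the same type as the classical carboxy-ylide olefinations of unprotected hydroxy aldehydes (lactols); the remote stereocentre is unaffected.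

**Step 5**
Reactants: 10 (9Z,17S)-17-hydroxyoctadec-9-enoic acid; 11 5-bromobenzene-1,3-diol (5-bromoresorcinol)
Product: 13 hansfordiol E [5-((8Z,16S)-16-hydroxyheptadec-8-en-1-yl)benzene-1,3-diol], via caesium carboxylate 12 (not isolated)
Conditions: 10 (1.0 equiv), Cs2CO3 (0.5 equiv), DMSO, 25 °C, 30 min; then 11 (1.5 equiv), Ir[dF(CF3)ppy]2(dtbbpy)PF6 (1 mol%), NiBr2·DME (5 mol%), 4,4′-di-tert-butyl-2,2′-bipyridine (7.5 mol%), phthalimide (1.0 equiv), degassed, 450 nm LEDs, 25 °C, 24 h; pH 5 work-up
Reagents that add atoms: none
Why: Proposed new method: a protecting-group-free decarboxylative C(sp3)–C(sp2) coupling of a free hydroxy fatty acid with an unprotected bromoresorcinol, run proton-buffered (exactly one caesium per CO2H, with phthalimide, pKa about 13 in DMSO, as nickel-stabilising additive and buffer) so that only the carboxylate (pKa about 12.5 in DMSO) and not the phenols (about 16–18) is ionised and no phenoxide is present to quench the photocatalyst or undergo C–O coupling; the excited trivalent iridium photocatalyst oxidises carboxylate 12 by single-electron transfer, CO2 is lost, the primary alkyl radical is captured by the aryl nickel bromide formed by oxidative addition of zerovalent nickel into the C–Br bond of 11, reductive elimination from trivalent nickel forms the aryl–C1′ bond, and divalent iridium returns monovalent nickel to zerovalent nickel; the Z-alkene (eight atoms from the radical, triplet energy far above that of the photocatalyst), the secondary alcohol and the stereocentre should be spectators because no hydrogen-atom-transfer catalyst is present; closest known reaction type: iridium/nickel metallaphotoredox decarboxylative arylation of aliphatic carboxylic acids with protected aryl bromides.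

**Compound list**
1 | 9-bromononanoic acid | OC(=O)CCCCCCCCBr | starting material
2 | (8-carboxyoctyl)triphenylphosphonium bromide | OC(=O)CCCCCCCC[P+](c1ccccc1)(c1ccccc1)c1ccccc1.[Br-] | intermediate
3 | 7-bromohept-1-ene | C=CCCCCCBr | starting material
4 | (S)-2-methyloxirane [(S)-propylene oxide] | C[C@H]1CO1 | starting material
5 | hept-6-en-1-ylmagnesium bromide | C=CCCCCC[Mg]Br | intermediate
6 | (2S)-dec-9-en-2-ol | C[C@H](O)CCCCCCC=C | intermediate
7 | (2S)-8-(1,2,4-trioxolan-3-yl)octan-2-ol (secondary ozonide, mixture at the ring carbon) | C[C@H](O)CCCCCCC1OCOO1 | intermediate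
8 | (8S)-8-hydroxynonanal | C[C@H](O)CCCCCCC=O | intermediate
9 | sodium 9-(triphenyl-λ5-phosphanylidene)nonanoate | [Na+].[O-]C(=O)CCCCCCCC=P(c1ccccc1)(c1ccccc1)c1ccccc1 | intermediate
10 | (9Z,17S)-17-hydroxyoctadec-9-enoic acid | C[C@H](O)CCCCCC/C=C\CCCCCCCC(=O)O | intermediate
11 | 5-bromobenzene-1,3-diol | Oc1cc(O)cc(Br)c1 | starting material
12 | caesium (9Z,17S)-17-hydroxyoctadec-9-enoate | [Cs+].[O-]C(=O)CCCCCCC/C=C\CCCCCC[C@H](C)O | intermediate
13 | hansfordiol E, 5-[(8Z,16S)-16-hydroxyheptadec-8-en-1-yl]benzene-1,3-diol | C[C@H](O)CCCCCC/C=C\CCCCCCCc1cc(O)cc(O)c1 | target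

**Step count**
Total steps: 5 (4 if salt 2 is bought instead of made). Longest linear sequence: 4 (4 → 6 → 8 → 10 → 13).

**Three steps most likely to fail**

Step 5 (the proposed new step). The risks are oxidation of the free phenols (directly or by proton-coupled electron transfer), nickel-mediated C–O coupling or aryl ester formation, and Z/E erosion by bromine radicals. The fallback uses known chemistry, sets out from 10 and 11, and changes the approach to protect–couple–deprotect. Compound 11 is protected (NaH, MOMCl, THF/DMF, 0 °C) as 1-bromo-3,5-bis(methoxymethoxy)benzene F1. F1 is coupled with 10 under the established base-promoted Ir/Ni decarboxylative arylation (Cs2CO3 1.5 equiv, same catalysts, phthalimide, DMSO, 450 nm) to give (2S,9Z)-17-[3,5-bis(methoxymethoxy)phenyl]heptadec-9-en-2-ol F2. The acetals are then removed with 2 M HCl in MeOH at 40 °C, and the route is rejoined at 13.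

Step 4. The risks are an insufficient Z:E ratio, aldol side reactions of 8, and poor solubility of the doubly charged ylide. The fallback sets out from 8 and fixes the geometry by alkyne semihydrogenation instead. Aldehyde 8 is homologated with dimethyl (1-diazo-2-oxopropyl)phosphonate (K2CO3, MeOH) to (2S)-dec-9-yn-2-ol F3. F3 is doubly lithiated (n-BuLi 2.1 equiv, THF/DMPU) and C-alkylated with lithium 8-bromooctanoate (from purchased 8-bromooctanoic acid, OC(=O)CCCCCCCBr) to give (17S)-17-hydroxyoctadec-9-ynoic acid F4. Hydrogenation of F4 over Pd/CaCO3 poisoned with Pb(OAc)2 and quinoline (H2, 1 atm, EtOAc) returns to the route at 10.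

Step 3. The risks are over-oxidation, hemiacetal oligomers, and loss of the small hydroxy aldehyde 8 on isolation. The fallback sets out from 4, swaps the roles of the Wittig partners, and avoids ozonolysis and 8 altogether. Purchased 1-bromo-6-chlorohexane (ClCCCCCCBr) is converted (Mg, THF, 20 °C, insertion at C–Br only) into 6-chlorohexylmagnesium bromide F5. F5 opens 4 (CuI 10 mol%, −30 °C) to give (2S)-9-chlorononan-2-ol F6. NaI and PPh3 in refluxing MeCN turn F6 into [(8S)-8-hydroxynonyl]triphenylphosphonium iodide F7. NaN(SiMe3)2 in THF gives the ylide (2S)-9-(triphenyl-λ5-phosphanylidene)nonan-2-ol F8, which is condensed at −78 °C with the sodium salt of purchased 9-oxononanoic acid (O=CCCCCCCCC(=O)O) to return to the route at 10.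

**Further compounds**
F1 | step 5 | 1-bromo-3,5-bis(methoxymethoxy)benzene | COCOc1cc(OCOC)cc(Br)c1
F2 | step 5 | (2S,9Z)-17-[3,5-bis(methoxymethoxy)phenyl]heptadec-9-en-2-ol | C[C@H](O)CCCCCC/C=C\CCCCCCCc1cc(OCOC)cc(OCOC)c1
F3 | step 4 | (2S)-dec-9-yn-2-ol | C[C@H](O)CCCCCCC#C
F4 | step 4 | (17S)-17-hydroxyoctadec-9-ynoic acid | C[C@H](O)CCCCCCC#CCCCCCCCC(=O)O
F5 | step 3 | 6-chlorohexylmagnesium bromide | ClCCCCCC[Mg]Br
F6 | step 3 | (2S)-9-chlorononan-2-ol | C[C@H](O)CCCCCCCCl
F7 | step 3 | [(8S)-8-hydroxynonyl]triphenylphosphonium iodide | C[C@H](O)CCCCCCC[P+](c1ccccc1)(c1ccccc1)c1ccccc1.[I-]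
F8 | step 3 | (2S)-9-(triphenyl-λ5-phosphanylidene)nonan-2-ol | C[C@H](O)CCCCCCC=P(c1ccccc1)(c1ccccc1)c1ccccc1
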